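## Retrosynthetic overview

1. Locants used here: rings B/C are a hydrindane, C-1 to C-7a (C-3 carries the CH2 link, C-4 the CH3 and lactone O, C-7 Br, C-7a the lactone C=O); ring D is the γ-lactone; ring A is C-1′(OH), C-2′H2, C-3′Me2, C-4′HBr, C-5′H2, C-6′H2.
2. Target 27 ⇐ acetate 26 ⇐ axial methyl ketone 25 (Baeyer–Villiger, retention) ⇐ acyclic dienyl carbinol 24, by a bromonium-initiated cyclization ended by a semipinacol shift that closes ring A (C-2′–C-3′ bond, C-4′–Br bond, C-1′–CH2 bond).
3. Enabling feature: ring A is a bromonium-opened prenyl end (C-4′HBr beside C-3′Me2) joined through C-2′H2 to the fully substituted C-1′, whose CH2 link to C-3 is equatorial and whose oxygen is axial and cis to Br. An anti cation–olefin addition places the incoming carbon exactly there, so the CH2 link is made to migrate in and the oxygen is put on afterwards with retention.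
4. 24 ⇐ keto bromolactone 18 + alkenylcerium from 6-methylhept-5-en-2-one; 18 ⇐ triene 15 by intramolecular Diels–Alder reaction (rings B and C; C-3a, C-7, C-7a) and protolactonization (ring D; C-4); C-3 comes from a rhodium-catalysed asymmetric dienyl addition to enone 9.
5. Order of ring formation: B and C together (step 10), D (step 11), A last (step 14).

Key step: step 14

Assumption: the sense of induction of the two chiral catalysts (BINAP–rhodium in step 9, thiophosphoramide in step 14) is taken from the usual models for (E)-enones and terminal prenyl groups; if either proves reversed, the antipodal ligand or catalyst is used.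

## Route

Step 1
Reactants: 1 prop-2-yn-1-ol; 2 but-3-en-1-ylmagnesium bromide
Product: 4 (Z)-2-(bromomethylidene)hex-5-en-1-ol, via magnesium chelate 3 (not isolated)
Conditions: 2 (2.5 equiv), CuI (10 mol%), Et2O/THF, 0 °C → reflux; then NBS, −40 → 0 °C; aq. NH4Cl
Reagents that add atoms: N-bromosuccinimide, O=C1CCC(=O)N1Br
Why: Copper-catalysed anti-carbomagnesiation of the propargylic alkoxide puts the alkyl group on C-2 and magnesium on C-3 cis to CH2O in the five-membered chelate 3, and bromination of the C–Mg bond with retention should fix the Z-bromoalkene (Br cis to CH2OH).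

Step 2
Reactants: 4 (Z)-2-(bromomethylidene)hex-5-en-1-ol
Product: 5 (Z)-2-(bromomethylidene)hex-5-enal
Conditions: MnO2 (15 equiv), CH2Cl2, rt, dark
Reagents that add atoms: none
Why: Allylic alcohol oxidation with MnO2 is neutral and should leave the bromoalkene geometry and the terminal alkene untouched.

Step 3
Reactants: 5 (Z)-2-(bromomethylidene)hex-5-enal
Product: 6 (Z)-2-(bromomethylidene)hex-5-enoic acid
Conditions: NaClO2, NaH2PO4, 2-methylbut-2-ene, t-BuOH/H2O, 0 °C → rt
Reagents that add atoms: sodium chlorite, [Na+].[O-]Cl=O
Why: Pinnick oxidation converts enals to enoic acids without touching alkenes, the hypochlorite being trapped by 2-methylbut-2-ene.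

Step 4
Reactants: 6 (Z)-2-(bromomethylidene)hex-5-enoic acid
Product: 7 tert-butyl (Z)-2-(bromomethylidene)hex-5-enoate
Conditions: tert-butyl 2,2,2-trichloroacetimidate, BF3·OEt2 (cat.), cyclohexane/CH2Cl2, rt
Reagents that add atoms: tert-butyl 2,2,2-trichloroacetimidate, CC(C)(C)OC(=N)C(Cl)(Cl)Cl
Why: Acid-catalysed imidate esterification transfers the tert-butyl group without a nucleophilic catalyst that could attack the β-bromoacrylate.

Step 5
Reactants: 7 tert-butyl (Z)-2-(bromomethylidene)hex-5-enoate; 8 but-3-en-2-one
Product: 9 tert-butyl (2Z,5E)-2-(bromomethylidene)-7-oxooct-5-enoate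
Conditions: 8 (3 equiv), second-generation Hoveyda–Grubbs catalyst (3 mol%), CH2Cl2, 40 °C
Reagents that add atoms: none
Why: Olefin cross-metathesis of a terminal alkene with an electron-poor partner should give the (E)-enone, while the trisubstituted bromoacrylate stays out of the reaction.

Step 6
Reactants: 10 2-methylprop-2-enal
Product: 12 (E)-3-bromo-2-methylprop-2-enal, via dibromide 11 (not isolated)
Conditions: Br2, CH2Cl2, 0 °C; then Et3N, 0 °C → rt
Reagents that add atoms: bromine, BrBr
Why: Bromine addition followed by base-induced dehydrobromination (anti elimination with Br turned away from the carbonyl group) should give the (E)-β-bromoenal.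

Step 7
Reactants: 12 (E)-3-bromo-2-methylprop-2-enal
Product: 13 (E)-1-bromo-2-methylbuta-1,3-diene
Conditions: Ph3PCH3Br, KOtBu, THF, 0 °C; then 12, −78 → 0 °C
Reagents that add atoms: methyltriphenylphosphonium bromide, C[P+](c1ccccc1)(c1ccccc1)c1ccccc1.[Br-]
Why: Wittig methylenation of the aldehyde builds the diene and does not touch the geometry of the bromoalkene.

Step 8
Reactants: 13 (E)-1-bromo-2-methylbuta-1,3-diene
Product: 14 (E)-4,4,5,5-tetramethyl-2-(2-methylbuta-1,3-dien-1-yl)-1,3,2-dioxaborolane
Conditions: B2pin2, PdCl2(PPh3)2 (3 mol%), PPh3 (6 mol%), KOPh, toluene, 50 °C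
Reagents that add atoms: bis(pinacolato)diboron, CC1(C)OB(OC1(C)C)B1OC(C)(C)C(C)(C)O1
Why: Miyaura borylation of an alkenyl bromide proceeds with retention of alkene geometry, and the weak base KOPh suppresses Suzuki homocoupling.

Step 9
Reactants: 9 tert-butyl (2Z,5E)-2-(bromomethylidene)-7-oxooct-5-enoate; 14 (E)-4,4,5,5-tetramethyl-2-(2-methylbuta-1,3-dien-1-yl)-1,3,2-dioxaborolane
Product: 15 tert-butyl (2Z,5S,6E)-2-(bromomethylidene)-7-methyl-5-(2-oxopropyl)nona-6,8-dienoate
Conditions: 14 (1.5 equiv), [RhCl(C2H4)2]2 (2.5 mol%), (R)-BINAP (6 mol%), K3PO4 (0.5 equiv), 1,4-dioxane/H2O (10:1), 40 °C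
Reagents that add atoms: none
Why: In this Hayashi–Miyaura reaction the dienyl group passes from boron to rhodium and adds 1,4 to the unhindered (E)-enone (the α-substituted bromoacrylate is a far poorer acceptor), the BINAP ligand directing it to the Si face of C-5 so that the (S) centre forms with the diene geometry retained.

Step 10
Reactants: 15 tert-butyl (2Z,5S,6E)-2-(bromomethylidene)-7-methyl-5-(2-oxopropyl)nona-6,8-dienoate
Product: 16 tert-butyl (3S,3aR,7S,7aS)-7-bromo-4-methyl-3-(2-oxopropyl)-1,2,3,3a,6,7-hexahydro-7aH-indene-7a-carboxylate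
Conditions: toluene (0.01 M), BHT (cat.), 170 °C, sealed tube
Reagents that add atoms: none
Why: In this intramolecular Diels–Alder reaction, A1,3 strain between the diene methyl group and C-3 holds C-3–H in the diene plane so the tethered dienophile adds to one diene face (C-3a), the ester and bromine lie endo with the tether exo to give the trans ring fusion (C-7a), and the Z-bromoacrylate geometry becomes the cis relation of Br and ester (C-7).

Step 11
Reactants: 16 tert-butyl (3S,3aR,7S,7aS)-7-bromo-4-methyl-3-(2-oxopropyl)-1,2,3,3a,6,7-hexahydro-7aH-indene-7a-carboxylate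
Product: 18 (3S,3aS,4R,7S,7aS)-7-bromo-4-hydroxy-4-methyl-3-(2-oxopropyl)octahydro-7aH-indene-7a-carboxylic acid 7a→4 lactone, via carboxylic acid 17 (not isolated)
Conditions: TfOH (0.3 equiv), CH2Cl2, 0 °C → rt
Reagents that add atoms: none
Why: Acid cleaves the tert-butyl ester to acid 17, Markovnikov protonation of the C-4=C-5 alkene gives the tertiary C-4 cation, and the angular carboxyl group closes the γ-lactone, which can only form cis-bridged and so fixes C-4 (protolactonization).

Step 12
Reactants: 19 6-methylhept-5-en-2-one; 20 2,4,6-triisopropylbenzenesulfonohydrazide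
Product: 21 (E)-N′-(6-methylhept-5-en-2-ylidene)-2,4,6-triisopropylbenzenesulfonohydrazide
Conditions: MeOH, HCl (cat.), rt
Reagents that add atoms: none
Why: Acid-catalysed condensation of a ketone with a sulfonyl hydrazide gives the hydrazone, with the sulfonamide group anti to the longer chain.

Step 13
Reactants: 21 (E)-N′-(6-methylhept-5-en-2-ylidene)-2,4,6-triisopropylbenzenesulfonohydrazide; 18 keto bromolactone (name as in step 11)
Product: 24 bromolactone 18 carrying a 2-hydroxy-2,7-dimethyl-3-methylideneoct-6-en-1-yl chain at C-3 in place of 2-oxopropyl (both carbinol epimers), via alkenyllithium 22 (not isolated), via alkenylcerium dichloride 23 (not isolated)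
Conditions: 21 (2 equiv), n-BuLi (4.1 equiv), THF, −78 → 0 °C; CeCl3, −78 °C; then 18, −78 °C; aq. NH4Cl
Reagents that add atoms: none
Why: The Shapiro reaction deprotonates the methyl side and gives the 2-lithio-1-alkene, and the derived organocerium reagent (nucleophilic, weakly basic) should add to the methyl ketone without enolization and without attack on the hindered lactone or the secondary bromide; the new carbinol centre forms unselectively and is destroyed in step 14.

Step 14
Reactants: 24 dienyl carbinol (name as in step 13)
Product: 25 bromolactone 18 carrying a [(1S,4S)-1-acetyl-4-bromo-3,3-dimethylcyclohexyl]methyl group at C-3 in place of 2-oxopropyl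
Conditions: DBDMH (1,3-dibromo-5,5-dimethylhydantoin, 1.1 equiv), (R)-BINOL-derived N-aryl thiophosphoramide (10 mol%), toluene/CH2Cl2, −90 → −60 °C
Reagents that add atoms: 1,3-dibromo-5,5-dimethylhydantoin, CC1(C)N(Br)C(=O)N(Br)C1=O
Why: Proposed new method: the chiral Lewis base transfers Br+ from DBDMH to the Si face of the CH carbon of the trisubstituted (most electron-rich) alkene, the 1,1-disubstituted alkene opens the bromonium ion anti at its tertiary carbon through a chair transition state, and the tertiary cation developing at C-1′ is quenched by an antiperiplanar 1,2-shift of the C-3 methylene group from the neighbouring carbinol carbon, which becomes the acetyl carbonyl (semipinacol). The closest known reaction types are the catalytic asymmetric bromonium-induced polyene cyclization with this catalyst class and the halonium- or oxocarbenium-triggered semipinacol rearrangement of allylic alcohols (Prins–pinacol type). Ring A closes by 6-endo-trig attack of the alkene on the tertiary bromonium carbon (Markovnikov, anti). C-4′ (S) is set by the catalyst, because the core stereocentres are too remote to distinguish the alkene faces; C-1′ (S) follows from the chair, in which bromine is equatorial and the migrating CH2 enters anti to the new C-2′–C-3′ bond, that is equatorial, leaving the acetyl group axial and cis to bromine. The step needs chemoselectivity for the trisubstituted alkene over the less nucleophilic 1,1-disubstituted allylic-alcohol alkene, and migration of CH2R in preference to CH3, which the higher migratory aptitude of the primary alkyl group and its preference to stand perpendicular to the alkene plane should secure; both carbinol epimers of 24 converge because that carbon becomes trigonal.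

Step 15
Reactants: 25 axial methyl ketone (name as in step 14)
Product: 26 bromolactone 18 carrying a [(1S,4S)-1-acetoxy-4-bromo-3,3-dimethylcyclohexyl]methyl group at C-3 in place of 2-oxopropyl
Conditions: (CF3CO)2O, urea·H2O2, Na2HPO4, CH2Cl2, 0 °C → rt
Reagents that add atoms: urea–hydrogen peroxide, NC(N)=O.OO
Why: In the Baeyer–Villiger oxidation the fully substituted C-1′ migrates in preference to methyl and with retention, so the oxygen takes the axial position cis to bromine; lactone and alkyl bromides are inert to the peracid.

Step 16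
Reactants: 26 tertiary acetate (name as in step 15)
Product: 27 CNP0282702.2
Conditions: K2CO3, MeOH, rt → 40 °C; dilute HCl work-up
Reagents that add atoms: none
Why: Transesterification removes the acetate without touching a stereocentre; the hindered bridged lactone re-closes if it opens, and the equatorial bromides have no antiperiplanar hydrogen or backside oxygen for elimination or displacement.

## Compound list

1 | prop-2-yn-1-ol | C#CCO | starting material
2 | but-3-en-1-ylmagnesium bromide | C=CCC[Mg]Br | starting material
3 | 4-(but-3-en-1-yl)-2,5-dihydro-1,2-oxamagnesole (cyclic alkenylmagnesium alkoxide) | C=CCCC1=C[Mg]OC1 | intermediate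
4 | (Z)-2-(bromomethylidene)hex-5-en-1-ol | C=CCC/C(=C/Br)CO | intermediate
5 | (Z)-2-(bromomethylidene)hex-5-enal | C=CCC/C(=C/Br)C=O | intermediate
6 | (Z)-2-(bromomethylidene)hex-5-enoic acid | C=CCC/C(=C/Br)C(=O)O | intermediate
7 | tert-butyl (Z)-2-(bromomethylidene)hex-5-enoate | C=CCC/C(=C/Br)C(=O)OC(C)(C)C | intermediate
8 | but-3-en-2-one | CC(=O)C=C | starting material
9 | tert-butyl (2Z,5E)-2-(bromomethylidene)-7-oxooct-5-enoate | CC(=O)/C=C/CC/C(=C/Br)C(=O)OC(C)(C)C | intermediate
10 | 2-methylprop-2-enal | CC(=C)C=O | starting material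
11 | 2,3-dibromo-2-methylpropanal (racemic) | CC(Br)(CBr)C=O | intermediate
12 | (E)-3-bromo-2-methylprop-2-enal | O=C/C(C)=C/Br | intermediate
13 | (E)-1-bromo-2-methylbuta-1,3-diene | C=C/C(C)=C/Br | intermediate
14 | (E)-4,4,5,5-tetramethyl-2-(2-methylbuta-1,3-dien-1-yl)-1,3,2-dioxaborolane | C=C/C(C)=C/B1OC(C)(C)C(C)(C)O1 | intermediate
15 | tert-butyl (2Z,5S,6E)-2-(bromomethylidene)-7-methyl-5-(2-oxopropyl)nona-6,8-dienoate | CC(=O)C[C@@H](/C=C(C)/C=C)CC/C(=C/Br)C(=O)OC(C)(C)C | intermediate
16 | tert-butyl (3S,3aR,7S,7aS)-7-bromo-4-methyl-3-(2-oxopropyl)-1,2,3,3a,6,7-hexahydro-7aH-indene-7a-carboxylate (trans-fused) | CC(=O)C[C@@H]1CC[C@]2(C(=O)OC(C)(C)C)[C@@H](Br)CC=C(C)[C@@H]12 | intermediate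
17 | (3S,3aR,7S,7aS)-7-bromo-4-methyl-3-(2-oxopropyl)-1,2,3,3a,6,7-hexahydro-7aH-indene-7a-carboxylic acid | CC(=O)C[C@@H]1CC[C@]2(C(=O)O)[C@@H](Br)CC=C(C)[C@@H]12 | intermediate
18 | (3S,3aS,4R,7S,7aS)-7-bromo-4-hydroxy-4-methyl-3-(2-oxopropyl)octahydro-7aH-indene-7a-carboxylic acid 7a→4 lactone (keto bromolactone) | CC(=O)C[C@@H]1CC[C@]23C(=O)O[C@](C)(CC[C@@H]2Br)[C@@H]13 | intermediate
19 | 6-methylhept-5-en-2-one | CC(=O)CCC=C(C)C | starting material
20 | 2,4,6-triisopropylbenzenesulfonohydrazide | CC(C)c1cc(C(C)C)c(S(=O)(=O)NN)c(C(C)C)c1 | starting material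
21 | (E)-N′-(6-methylhept-5-en-2-ylidene)-2,4,6-triisopropylbenzenesulfonohydrazide | CC(C)=CCC/C(C)=N/NS(=O)(=O)c1c(C(C)C)cc(C(C)C)cc1C(C)C | intermediate
22 | (6-methylhepta-1,5-dien-2-yl)lithium | [Li]C(=C)CCC=C(C)C | intermediate
23 | dichloro(6-methylhepta-1,5-dien-2-yl)cerium | Cl[Ce](Cl)C(=C)CCC=C(C)C | intermediate
24 | bromolactone 18 with a 2-hydroxy-2,7-dimethyl-3-methylideneoct-6-en-1-yl chain at C-3 in place of 2-oxopropyl (carbinol epimers) | CC(C)=CCCC(=C)C(C)(O)C[C@@H]1CC[C@]23C(=O)O[C@](C)(CC[C@@H]2Br)[C@@H]13 | intermediate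
25 | bromolactone 18 with a [(1S,4S)-1-acetyl-4-bromo-3,3-dimethylcyclohexyl]methyl group at C-3 in place of 2-oxopropyl (acetyl axial, cis to Br) | CC1(C)C[C@@](C(C)=O)(C[C@@H]2CC[C@]34C(=O)O[C@](C)(CC[C@@H]3Br)[C@@H]24)CC[C@@H]1Br | intermediate
26 | bromolactone 18 with a [(1S,4S)-1-acetoxy-4-bromo-3,3-dimethylcyclohexyl]methyl group at C-3 in place of 2-oxopropyl | CC1(C)C[C@@](OC(C)=O)(C[C@@H]2CC[C@]34C(=O)O[C@](C)(CC[C@@H]3Br)[C@@H]24)CC[C@@H]1Br | intermediate
27 | CNP0282702.2: bromolactone 18 with a [(1S,4S)-4-bromo-1-hydroxy-3,3-dimethylcyclohexyl]methyl group at C-3 in place of 2-oxopropyl | CC1(C)C[C@@](O)(C[C@@H]2CC[C@]34C(=O)O[C@](C)(CC[C@@H]3Br)[C@@H]24)CC[C@@H]1Br | target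

## Step count and risks

Total step count: 16. Longest linear sequence: 12 steps (steps 1–5, 9–11, 13–16).

Steps most likely to fail:

**Step 14 (Proposed new method).** The catalyst may control the bromonium face poorly. The free tertiary hydroxyl may capture the bromonium ion (bromoetherification). The cation may lose a proton, or methyl may migrate instead of the methylene group. Fallback, setting out from 18 and coming back at 27, with the side chain added to a finished ring A ketone instead of being migrated:
- Baeyer–Villiger oxidation of 18 (CF3CO3H, Na2HPO4; CH2 migrates in preference to CH3) would give acetoxymethyl bromolactone F1.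
- Methanolysis (K2CO3, MeOH) would give hydroxymethyl bromolactone F2, and I2, PPh3, imidazole would give iodomethyl bromolactone F3.
- In parallel, 19 would be converted (LDA, TBSCl, −78 °C) into the kinetic silyl enol ether tert-butyldimethyl[(6-methylhepta-1,5-dien-2-yl)oxy]silane F4.
- Bromonium-induced cyclization of F4 with the enol silane as terminator (DBDMH and the same thiophosphoramide; Et2SBr·SbCl5Br as a racemic reserve, the diastereomeric coupling products then being separated) would give (S)-4-bromo-3,3-dimethylcyclohexan-1-one F5.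
- Barbier coupling of F3 with F5 (SmI2, NiI2 cat., THF, 0 °C) should add the primary alkyl group to the ketone from the equatorial side, away from the axial C-3′ methyl group, and give 27 directly.

**Step 10.** Endo/exo discrimination may be poor and lead to the cis-fused hydrindane, and the hindered bromoacrylate may react slowly enough for thermal loss of isobutene or HBr to compete. Fallback, setting out from 4 and coming back at 17, with an aldehyde-activated, Lewis-acid-promoted cycloaddition:
- Silylation of 4 (TBSCl, imidazole) would give silyl ether F6.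
- Cross-metathesis with 8 would give silyloxy enone F7, and rhodium-catalysed addition of 14 as in step 9 would give silyloxy triene F8.
- HF·pyridine would give allylic alcohol F9, and MnO2 would give the (Z)-bromoenal triene F10.
- Me2AlCl (2.2 equiv, CH2Cl2, −78 °C) should promote an aldehyde-endo intramolecular Diels–Alder reaction to the trans-fused aldehyde F11.
- Pinnick oxidation would give acid 17, which is lactonized as in step 11.

**Step 9.** The conjugated diene of 14 and of the product may bind and inhibit rhodium, the dienylboronate may protodeboronate, and facial selectivity may be low. Fallback, setting out from 9 and coming back at 15, with the diene completed only after the C–C bond is formed: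
- The same rhodium-catalysed addition with commercial 4,4,5,5-tetramethyl-2-(2-methylprop-1-en-1-yl)-1,3,2-dioxaborolane would give isobutenyl ketone F12.
- Allylic oxidation of the (E)-methyl group (SeO2 cat., t-BuOOH, CH2Cl2, then MnO2) would give the (E)-enal F13.
- Aldehyde-selective Wittig methylenation (Ph3P=CH2, THF, −78 °C) would give 15.

Further compounds
F1 | step 14 | acetoxymethyl bromolactone (18 with CH2OAc in place of 2-oxopropyl) | CC(=O)OC[C@@H]1CC[C@]23C(=O)O[C@](C)(CC[C@@H]2Br)[C@@H]13
F2 | step 14 | hydroxymethyl bromolactone | OC[C@@H]1CC[C@]23C(=O)O[C@](C)(CC[C@@H]2Br)[C@@H]13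
F3 | step 14 | iodomethyl bromolactone | IC[C@@H]1CC[C@]23C(=O)O[C@](C)(CC[C@@H]2Br)[C@@H]13
F4 | step 14 | tert-butyldimethyl[(6-methylhepta-1,5-dien-2-yl)oxy]silane | C=C(CCC=C(C)C)O[Si](C)(C)C(C)(C)C
F5 | step 14 | (S)-4-bromo-3,3-dimethylcyclohexan-1-one | CC1(C)CC(=O)CC[C@@H]1Br
F6 | step 10 | (Z)-{[2-(bromomethylidene)hex-5-en-1-yl]oxy}(tert-butyl)dimethylsilane | C=CCC/C(=C/Br)CO[Si](C)(C)C(C)(C)C
F7 | step 10 | (3E,7Z)-8-bromo-7-{[(tert-butyldimethylsilyl)oxy]methyl}octa-3,7-dien-2-one | CC(=O)/C=C/CC/C(=C/Br)CO[Si](C)(C)C(C)(C)C
F8 | step 10 | silyloxy triene (15 with CH2OTBS in place of the ester group) | CC(=O)C[C@@H](/C=C(C)/C=C)CC/C(=C/Br)CO[Si](C)(C)C(C)(C)C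
F9 | step 10 | allylic alcohol triene (15 with CH2OH in place of the ester group) | CC(=O)C[C@@H](/C=C(C)/C=C)CC/C(=C/Br)CO
F10 | step 10 | (Z)-bromoenal triene (15 with CHO in place of the ester group) | CC(=O)C[C@@H](/C=C(C)/C=C)CC/C(=C/Br)C=O
F11 | step 10 | trans-fused cycloadduct aldehyde (16 with CHO in place of the ester group) | CC(=O)C[C@@H]1CC[C@]2(C=O)[C@@H](Br)CC=C(C)[C@@H]12
F12 | step 9 | isobutenyl ketone (15 with a 2-methylprop-1-en-1-yl group in place of the dienyl group) | CC(=O)C[C@@H](C=C(C)C)CC/C(=C/Br)C(=O)OC(C)(C)C
F13 | step 9 | (E)-enal (15 with CHO in place of the terminal vinyl group) | CC(=O)C[C@@H](/C=C(C)/C=O)CC/C(=C/Br)C(=O)OC(C)(C)C
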